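**Retrosynthetic overview** (azaphilone numbering: O2, C1, C3, C4, C4a, C5–C8, C8a)
1. The pyran ring is closed last: in acid the C1 alcohol condenses with the C3 ketone of a vinylogous 1,5-diketone, in the same operation that removes all protecting groups.
2. The carbocycle is closed first, at C4a–C8a: a Ti(III) epoxide-opening/6-exo-dig radical cyclisation onto an ynone sets C8a and frees the C1 alcohol.
3. The cyclisation substrate comes from a C6 aldehyde, the propargyl dianion (C5–C4a–C4) and an enal-ester (C3 plus side chain), followed by double oxidation.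
4. C7 and C8 come from Sharpless epoxidation of a (Z)-dienol and invertive opening of the epoxide at C8 by the protected orsellinic acid, so the hindered ester is made by O-alkylation.
5. The orsellinate comes from self-condensation of methyl acetoacetate; the (Z)-dienol from anti-carbomagnesiation/vinylation of propargyl alcohol.

**Step 1**
Reactants: 1 methyl acetoacetate (2 equiv)
Product: 2 methyl 2,4-dihydroxy-6-methylbenzoate (methyl orsellinate)
Conditions: NaH, THF, 0 °C; n-BuLi, −78 °C → rt → reflux; aq. HCl
Reagents that add atoms: none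
Why: Self-condensation of the acetoacetate dianion (γ-Claisen acylation, then intramolecular aldol, dehydration and aromatisation) is a known one-pot route to methyl orsellinate.

**Step 2**
Reactants: 2 methyl orsellinate
Product: 3 methyl 2,4-bis(methoxymethoxy)-6-methylbenzoate
Conditions: NaH, MOMCl, DMF, 0 °C → rt
Reagents that add atoms: chloromethyl methyl ether, COCCl
Why: Williamson O-alkylation; NaH is needed to alkylate the hydrogen-bonded 2-OH as well as the 4-OH.

**Step 3**
Reactants: 3 bis-MOM methyl ester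
Product: 4 2,4-bis(methoxymethoxy)-6-methylbenzoic acid
Conditions: KOH, MeOH/H2O, reflux; citric acid to pH 4, 0 °C
Reagents that add atoms: KOH/water (O of the acid), [K+].[OH-]
Why: Saponification of the hindered benzoate; MOM ethers survive base and the mild acidification.

**Step 4**
Reactants: 5 propargyl alcohol; 6 vinyl bromide
Product: 7 (2Z)-2-methylpenta-2,4-dien-1-ol (CH2OH and vinyl cis)
Conditions: MeMgBr (3 equiv), CuI (10 mol %), THF, −10 °C → rt; then 6 (3 equiv), Pd(PPh3)4 (3 mol %), rt → 40 °C
Reagents that add atoms: methylmagnesium bromide, C[Mg]Br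
Why: Cu-catalysed anti-carbomagnesiation of propargyl alcohol (Duboudin–Normant) gives the five-membered Mg chelate with Mg cis to CH2O, and stereoretentive Kumada coupling of this alkenyl-Mg with vinyl bromide gives the Z-dienol in one pot.

**Step 5**
Reactants: 7 (Z)-dienol
Product: 8 [(2S,3R)-3-ethenyl-2-methyloxiran-2-yl]methanol (cis epoxide)
Conditions: Ti(OiPr)4 (10 mol %), L-(+)-DIPT (12 mol %), t-BuOOH, 4 Å MS, CH2Cl2, −20 °C
Reagents that add atoms: tert-butyl hydroperoxide, CC(C)(C)OO
Why: Sharpless asymmetric epoxidation reacts only at the allylic alkene; the L-(+)-tartrate sets the 2S centre (future C7) and, with the Z geometry, the 3R centre (future C8 before inversion).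

**Step 6**
Reactants: 8 epoxy alcohol; 4 protected orsellinic acid
Product: 9 (2S,3S)-1,2-dihydroxy-2-methylpent-4-en-3-yl 2,4-bis(methoxymethoxy)-6-methylbenzoate
Conditions: Ti(OiPr)4 (1.5 equiv), 4 (1.3 equiv), CH2Cl2, rt; aq. Rochelle salt
Reagents that add atoms: none
Why: Caron–Sharpless Ti(OiPr)4-mediated opening: the carboxylate attacks the Ti-bound epoxy alkoxide at the allylic C3 by SN2 (inversion), giving the anti tertiary-OH/secondary-ester relationship of C7/C8.

**Step 7**
Reactants: 9 diol ester
Product: 10 (2S,3S)-2-methyl-1,2-bis(triethylsilyloxy)pent-4-en-3-yl 2,4-bis(methoxymethoxy)-6-methylbenzoate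
Conditions: TESOTf (2.6 equiv), 2,6-lutidine, CH2Cl2, −78 → 0 °C
Reagents that add atoms: triethylsilyl triflate, CC[Si](CC)(CC)OS(=O)(=O)C(F)(F)F
Why: Silyl triflate silylates the primary and the tertiary hydroxyl; the tertiary TES ether later prevents oxa-Michael closure to a 3(2H)-furanone.

**Step 8**
Reactants: 10 bis-TES ether
Product: 11 (1S,2S)-2-methyl-1-(oxiran-2-yl)-2,3-bis(triethylsilyloxy)propyl 2,4-bis(methoxymethoxy)-6-methylbenzoate (about 1:1 at the oxirane carbon)
Conditions: CF3COCH3, Oxone, NaHCO3, MeCN/aq. Na2EDTA, 0 °C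
Reagents that add atoms: methyl(trifluoromethyl)dioxirane formed in situ from Oxone, CC1(OO1)C(F)(F)F
Why: In situ dioxirane epoxidation of the deactivated terminal alkene, done while no free secondary alcohol is present; the new oxirane centre need not be controlled because it becomes a radical in Step 13.

**Step 9**
Reactants: 11 epoxide
Product: 12 (1S,2R)-2-methyl-1-(oxiran-2-yl)-3-oxo-2-(triethylsilyloxy)propyl 2,4-bis(methoxymethoxy)-6-methylbenzoate
Conditions: (COCl)2, DMSO, CH2Cl2, −78 → −30 °C; Et3N, → 0 °C
Reagents that add atoms: none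
Why: Swern conditions cleave and oxidise a primary TES ether directly to the aldehyde while the tertiary TES ether and the epoxide survive; the aldehyde has no α-hydrogen.

**Step 10**
Reactants: 13 tert-butyl (2E)-but-2-enoate (tert-butyl crotonate)
Product: 14 tert-butyl (2E)-4-oxobut-2-enoate
Conditions: SeO2 (1.1 equiv), wet 1,4-dioxane, reflux
Reagents that add atoms: selenium dioxide, O=[Se]=O
Why: Riley allylic oxidation of the γ-methyl group of a crotonate gives the (E)-4-oxo-enoate.

**Step 11**
Reactants: 12 aldehyde; 15 propargyl bromide; 14 enal ester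
Product: 16 tert-butyl (2E,9S,10S)-10-{[2,4-bis(methoxymethoxy)-6-methylbenzoyl]oxy}-4,8-dihydroxy-9-methyl-10-(oxiran-2-yl)-9-(triethylsilyloxy)dec-2-en-5-ynoate (mixture at C4, C8 and the oxirane carbon)
Conditions: 15, n-BuLi (2 equiv), TMEDA, Et2O–hexane, −78 °C; add 12, −78 °C; then 14, −78 °C; AcOH quench at −78 °C
Reagents that add atoms: none
Why: 1,3-Dilithiopropyne adds through its propargylic carbon to 12, and the remaining lithium acetylide then adds 1,2 to enal 14 (sequential carbonyl additions); both new carbinol centres are oxidised away in Step 12.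

**Step 12**
Reactants: 16 diol
Product: 17 tert-butyl (2E,9R,10S)-10-{[2,4-bis(methoxymethoxy)-6-methylbenzoyl]oxy}-9-methyl-10-(oxiran-2-yl)-4,8-dioxo-9-(triethylsilyloxy)dec-2-en-5-ynoate (used crude at once)
Conditions: Dess–Martin periodinane (3 equiv), NaHCO3, CH2Cl2, 0 °C → rt; fast filtration
Reagents that add atoms: none
Why: Buffered Dess–Martin oxidation converts both secondary alcohols to ketones without acid or base that would isomerise the CH2 between the ketone and the ynone.

**Step 13**
Reactants: 17 epoxy ynedione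
Product: 18 (1S,2S,6R)-3-[(3E)-5-tert-butoxy-2,5-dioxopent-3-en-1-ylidene]-2-(hydroxymethyl)-6-methyl-5-oxo-6-(triethylsilyloxy)cyclohexyl 2,4-bis(methoxymethoxy)-6-methylbenzoate (exocyclic C=C and keto–enol mixture)
Conditions: Cp2TiCl (from Cp2TiCl2 2.5 equiv, Mn dust), added slowly to 17 (2 mM, degassed THF), 0 °C → rt; aq. NaH2PO4
Reagents that add atoms: none
Why: Nugent–RajanBabu reaction: Cp2TiCl opens the terminal epoxide to the secondary C8a radical bearing CH2O–Ti, which closes 6-exo-dig onto the ynone β-carbon (C4a) in a polarity-matched Giese-type addition; a chair transition state with the C8 ester and CH2OTi both equatorial gives the trans (8aS) centre, and the α-acyl vinyl radical is reduced and protonated.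

**Step 14**
Reactants: 18 hydroxy ene-dione
Product: 19 target
Conditions: TFA/CH2Cl2/H2O (10:10:1), 1,3-dimethoxybenzene (scavenger), 0 °C → rt; reverse-phase HPLC
Reagents that add atoms: none
Why: Acid removes the TES ether, both MOM ethers and the tert-butyl ester, and the C1 alcohol condenses with the C3 ketone of the enolised 1,5-diketone (hemiketal, then dehydration) to the conjugated vinylogous ester; C7 and C8 are untouched, and the acid-epimerisable C8a should settle in the (presumably more stable) trans-diequatorial arrangement.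

**Compound list**
1 | methyl acetoacetate | CC(=O)CC(=O)OC | starting material
2 | methyl 2,4-dihydroxy-6-methylbenzoate | COC(=O)c1c(C)cc(O)cc1O | intermediate
3 | methyl 2,4-bis(methoxymethoxy)-6-methylbenzoate | COCOc1cc(C)c(C(=O)OC)c(OCOC)c1 | intermediate
4 | 2,4-bis(methoxymethoxy)-6-methylbenzoic acid | COCOc1cc(C)c(C(=O)O)c(OCOC)c1 | intermediate
5 | propargyl alcohol | OCC#C | starting material
6 | vinyl bromide | C=CBr | starting material
7 | (2Z)-2-methylpenta-2,4-dien-1-ol | OC/C(C)=C\C=C | intermediate
8 | [(2S,3R)-3-ethenyl-2-methyloxiran-2-yl]methanol | OC[C@]1(C)O[C@@H]1C=C | intermediate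
9 | (2S,3S)-1,2-dihydroxy-2-methylpent-4-en-3-yl 2,4-bis(methoxymethoxy)-6-methylbenzoate | Cc1cc(OCOC)cc(OCOC)c1C(=O)O[C@@H](C=C)[C@@](C)(O)CO | intermediate
10 | (2S,3S)-2-methyl-1,2-bis(triethylsilyloxy)pent-4-en-3-yl 2,4-bis(methoxymethoxy)-6-methylbenzoate | Cc1cc(OCOC)cc(OCOC)c1C(=O)O[C@@H](C=C)[C@@](C)(O[Si](CC)(CC)CC)CO[Si](CC)(CC)CC | intermediate
11 | (1S,2S)-2-methyl-1-(oxiran-2-yl)-2,3-bis(triethylsilyloxy)propyl 2,4-bis(methoxymethoxy)-6-methylbenzoate (oxirane epimers) | Cc1cc(OCOC)cc(OCOC)c1C(=O)O[C@@H](C1CO1)[C@@](C)(O[Si](CC)(CC)CC)CO[Si](CC)(CC)CC | intermediate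
12 | (1S,2R)-2-methyl-1-(oxiran-2-yl)-3-oxo-2-(triethylsilyloxy)propyl 2,4-bis(methoxymethoxy)-6-methylbenzoate | Cc1cc(OCOC)cc(OCOC)c1C(=O)O[C@@H](C1CO1)[C@@](C)(O[Si](CC)(CC)CC)C=O | intermediate
13 | tert-butyl (2E)-but-2-enoate | C/C=C/C(=O)OC(C)(C)C | starting material
14 | tert-butyl (2E)-4-oxobut-2-enoate | O=C/C=C/C(=O)OC(C)(C)C | intermediate
15 | propargyl bromide | BrCC#C | starting material
16 | tert-butyl (2E,9S,10S)-10-(aroyloxy)-4,8-dihydroxy-9-methyl-10-(oxiran-2-yl)-9-(triethylsilyloxy)dec-2-en-5-ynoate (aroyl = 2,4-bis(methoxymethoxy)-6-methylbenzoyl) | Cc1cc(OCOC)cc(OCOC)c1C(=O)O[C@@H](C1CO1)[C@@](C)(O[Si](CC)(CC)CC)C(O)CC#CC(O)/C=C/C(=O)OC(C)(C)C | intermediate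
17 | tert-butyl (2E,9R,10S)-10-(aroyloxy)-9-methyl-10-(oxiran-2-yl)-4,8-dioxo-9-(triethylsilyloxy)dec-2-en-5-ynoate | Cc1cc(OCOC)cc(OCOC)c1C(=O)O[C@@H](C1CO1)[C@@](C)(O[Si](CC)(CC)CC)C(=O)CC#CC(=O)/C=C/C(=O)OC(C)(C)C | intermediate
18 | (1S,2S,6R)-3-[(3E)-5-tert-butoxy-2,5-dioxopent-3-en-1-ylidene]-2-(hydroxymethyl)-6-methyl-5-oxo-6-(triethylsilyloxy)cyclohexyl 2,4-bis(methoxymethoxy)-6-methylbenzoate | Cc1cc(OCOC)cc(OCOC)c1C(=O)O[C@H]1[C@H](CO)C(=CC(=O)/C=C/C(=O)OC(C)(C)C)CC(=O)[C@]1(C)O[Si](CC)(CC)CC | intermediate
19 | (2E)-3-[(7R,8S,8aS)-8-(2,4-dihydroxy-6-methylbenzoyloxy)-7-hydroxy-7-methyl-6-oxo-6,7,8,8a-tetrahydro-1H-isochromen-3-yl]prop-2-enoic acid | Cc1cc(O)cc(O)c1C(=O)O[C@H]1[C@@H]2COC(/C=C/C(=O)O)=CC2=CC(=O)[C@]1(C)O | target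

**Totals**
Total steps: 14. Longest linear sequence: 11 (Steps 1, 2, 3, 6, 7, 8, 9, 11, 12, 13, 14).

**Three steps most likely to fail**
- **Step 13 (Ti(III) radical cyclisation).** Cp2TiCl may reduce the electron-poor ene-ynedione or trap the C8a radical (deoxygenation) before ring closure. Fallback: change the radical precursor and mediator. Dihydroxylate the vinyl group of 10, silylate the primary OH, convert the secondary OH to its imidazolyl thiocarbonate, carry it through Steps 9–12, and cyclise with (TMS)3SiH/Et3B–O2 (Barton–McCombie-type radical generation, no low-valent metal).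
- **Step 12 (ynedione 17).** The CH2 between the ketone and the ynone may isomerise to an allenyl diketone or furan. Fallback: change the oxidation-state timing. Oxidise only the propargylic alcohol (MnO2), cyclise the mono-ynone with C6 kept as a carbinol, close the pyran, then oxidise the now-allylic C6–OH with MnO2 before deprotection.
- **Step 6 (epoxide opening).** The vinyl epoxide may open with poor regio- or stereo-fidelity (SN1 or SN2′) with the bulky acid. Fallback: open 8 with benzoic acid under the same Ti conditions, protect the other two hydroxyls, remove the benzoate, and install the orsellinate with retention by alkoxide opening of 7-(methoxymethoxy)-2,2,5-trimethyl-4H-1,3-benzodioxin-4-one.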